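**Strategy.** Ring B is closed onto a finished ring A by a one-pot [3+3] spiroannulation. A ring A epoxide carrying a two-carbon zinc arm (C5–C4) is joined at C4 to C3 of a (Z)-bromoiodo diene by Negishi coupling. A Lewis acid then makes the diene terminus C1 open the tetrasubstituted C6–C7 epoxide at C6. The step exploits that in ring A the tertiary C7 hydroxyl lies anti to the C6–C1 bond: anti epoxide opening creates the spiro centre C6 and leaves the C7 oxygen in place, while the coupling fixes the E bromomethylidene on C3 of ring B. The precursors are an epoxy iodide made from (4R,6R)-actinol and (Z)-1-bromo-2-iodobuta-1,3-diene.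

Key step: step 9

Numbering used in the text (chamigrane): spiro carbon C6; ring B C1–C5 with C1=C2 and C3=C15HBr; ring A C7–C11 with C7 the carbinol, C9 the CHBr carbon and C11 the CMe2 carbon.

Assumption: (4R,6R)-actinol, the known two-enzyme reduction product of ketoisophorone, is taken as a purchasable chiral-pool ketone.

**Step 1**
Reactants: 1 (4R,6R)-4-hydroxy-2,2,6-trimethylcyclohexanone (actinol); 2 2,4,6-triisopropylbenzenesulfonyl hydrazide
Product: 3 N'-[(4R,6R)-4-hydroxy-2,2,6-trimethylcyclohexylidene]-2,4,6-triisopropylbenzenesulfonohydrazide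
Conditions: cat. HCl, MeCN, 25 °C
Reagents that add atoms: none
Why: Acid-catalysed condensation of the hindered ketone with the sulfonyl hydrazide should give the hydrazone needed for a Shapiro reaction and leaves the secondary carbinol (the later C9) untouched.

**Step 2**
Reactants: 3 the trisylhydrazone; 4 oxirane
Product: 6 (1R)-4-(2-hydroxyethyl)-3,5,5-trimethylcyclohex-3-en-1-ol, via vinyllithium alkoxide 5 (not isolated)
Conditions: n-BuLi (3.3 equiv), TMEDA, THF–hexane, −78 → 0 °C; then oxirane, −78 → 25 °C; H2O
Reagents that add atoms: none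
Why: Shapiro reaction: the trianion should lose sulfinate and N2 towards the only α-hydrogen, giving the tetrasubstituted vinyllithium regiospecifically, which opens oxirane to install C5–C4 as a 2-hydroxyethyl arm without touching the carbinol stereocentre.

**Step 3**
Reactants: 6 the diol
Product: 7 (1R)-4-(2-iodoethyl)-3,5,5-trimethylcyclohex-3-en-1-ol
Conditions: I2, PPh3, imidazole, CH2Cl2, 0 °C
Reagents that add atoms: iodine, II
Why: Garegg–Samuelsson iodination (Appel type) should be selective for the primary alcohol over the ring secondary alcohol.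

**Step 4**
Reactants: 7 the hydroxy iodide
Product: 8 (1S,3S,6R)-6-(2-iodoethyl)-1,5,5-trimethyl-7-oxabicyclo[4.1.0]heptan-3-ol (epoxide oxygen cis to the hydroxyl)
Conditions: VO(acac)2 (5 mol %), t-BuOOH, CH2Cl2, 0 → 25 °C
Reagents that add atoms: tert-butyl hydroperoxide, CC(C)(C)OO
Why: Vanadium-catalysed epoxidation directed by the homoallylic hydroxyl should deliver oxygen to the tetrasubstituted alkene on the hydroxyl face, which is also the face opposite the pseudoaxial methyl, and so sets the C6 and C7 oxygen configuration syn to the carbinol.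

**Step 5**
Reactants: 8 the epoxy alcohol
Product: 9 (1R,4R,6S)-4-bromo-1-(2-iodoethyl)-2,2,6-trimethyl-7-oxabicyclo[4.1.0]heptane (bromine trans to the epoxide oxygen)
Conditions: CBr4, PPh3, 2,6-lutidine, CH2Cl2, 0 °C
Reagents that add atoms: carbon tetrabromide, BrC(Br)(Br)Br
Why: Appel bromination should displace the oxyphosphonium group by SN2 with inversion, which sets the C9 bromide trans to the epoxide oxygen, while the tertiary epoxide and the primary iodide are not attacked under buffered conditions.

**Step 6**
Reactants: 10 bromoethene (vinyl bromide); 11 ethynyltrimethylsilane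
Product: 12 trimethyl(but-3-en-1-yn-1-yl)silane
Conditions: PdCl2(PPh3)2 (2 mol %), CuI (4 mol %), Et3N, THF, 25 °C
Reagents that add atoms: none
Why: Sonogashira coupling of a vinyl halide with a terminal alkyne should give the silyl enyne.

**Step 7**
Reactants: 12 the silyl enyne
Product: 13 1-bromobut-3-en-1-yne (kept as a cold solution)
Conditions: NBS, AgNO3 (10 mol %), acetone, 25 °C, dark
Reagents that add atoms: N-bromosuccinimide, O=C1CCC(=O)N1Br
Why: Silver-catalysed bromodesilylation should convert the alkynylsilane directly into the 1-bromoalkyne.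

**Step 8**
Reactants: 13 the bromoenyne
Product: 14 (1Z)-1-bromo-2-iodobuta-1,3-diene
Conditions: LiI, AcOH, 25–40 °C
Reagents that add atoms: lithium iodide, [Li+].[I-]
Why: Anti hydroiodination of a 1-bromoalkyne: iodide should add to the carbon bearing the vinyl group and the proton to the bromine-bearing carbon from the opposite side, which puts bromine and iodine cis (Z).

**Step 9**
Reactants: 9 the bromo epoxy iodide; 14 the bromoiodo diene
Product: 17 (1S,3R,6S)-3-bromo-9-[(E)-bromomethylidene]-1,5,5-trimethylspiro[5.5]undec-7-en-1-ol, via alkylzinc iodide 15 (not isolated), via epoxy triene 16 (not isolated)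
Conditions: Zn dust, LiCl, THF, 25 °C; then 14, Pd(PPh3)4 (5 mol %), 0 → 25 °C; then solvent exchange to CH2Cl2, MeAlCl2, −78 → −40 °C; aq. NaHCO3 (one pot, no work-up between stages)
Reagents that add atoms: none
Why: Zinc should insert only into the primary C–I bond (the secondary bromide and the epoxide react more slowly), and Pd(PPh3)4 should couple the alkylzinc with the C–I bond of 14 with retention, which forms C4–C3 and fixes bromine cis to C4; this is a Negishi sp3–sp2 coupling of the kind known for 1-bromo-2-iodoalkenes. MeAlCl2 then ionizes the C6–O bond of the epoxide as the terminal CH2 of the diene attacks C6 from the opposite face, and loss of a proton from C1 of the bromine-stabilized allyl cation restores the diene; the closest known reaction type is the Lewis acid epoxide-initiated cation–olefin cyclization. Ring B closes in a 6-endo-trig mode on the diene (6-exo at the epoxide) through a chair transition state. C6 is set by inversion at the epoxide carbon, so C1 ends anti to the C7 oxygen, whose configuration comes unchanged from the directed epoxidation. The equatorial bromine at C9 holds the half-chair in which attack at C6 is the trans-diaxial (Fürst–Plattner) opening and the pseudoaxial C11 methyl lies on the far face. The step needs attack by C1 and not by C15, and no 1,2-shift: the six-membered chair and the unhindered terminal CH2 should favour the first, and low temperature the second.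

**Compound list**
1 | (4R,6R)-4-hydroxy-2,2,6-trimethylcyclohexanone | C[C@@H]1C[C@@H](O)CC(C)(C)C1=O | starting material
2 | 2,4,6-triisopropylbenzenesulfonyl hydrazide | CC(C)c1cc(C(C)C)c(S(=O)(=O)NN)c(C(C)C)c1 | starting material
3 | N'-[(4R,6R)-4-hydroxy-2,2,6-trimethylcyclohexylidene]-2,4,6-triisopropylbenzenesulfonohydrazide (C=N geometry not defined) | C[C@@H]1C[C@@H](O)CC(C)(C)C1=NNS(=O)(=O)c1c(C(C)C)cc(C(C)C)cc1C(C)C | intermediate
4 | oxirane | C1CO1 | starting material
5 | lithium (1R)-4-lithio-3,5,5-trimethylcyclohex-3-en-1-olate | CC1=C([Li])C(C)(C)C[C@H](O[Li])C1 | intermediate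
6 | (1R)-4-(2-hydroxyethyl)-3,5,5-trimethylcyclohex-3-en-1-ol | CC1=C(CCO)C(C)(C)C[C@H](O)C1 | intermediate
7 | (1R)-4-(2-iodoethyl)-3,5,5-trimethylcyclohex-3-en-1-ol | CC1=C(CCI)C(C)(C)C[C@H](O)C1 | intermediate
8 | (1S,3S,6R)-6-(2-iodoethyl)-1,5,5-trimethyl-7-oxabicyclo[4.1.0]heptan-3-ol | C[C@]12C[C@@H](O)CC(C)(C)[C@@]1(CCI)O2 | intermediate
9 | (1R,4R,6S)-4-bromo-1-(2-iodoethyl)-2,2,6-trimethyl-7-oxabicyclo[4.1.0]heptane | C[C@]12C[C@H](Br)CC(C)(C)[C@@]1(CCI)O2 | intermediate
10 | bromoethene | C=CBr | starting material
11 | ethynyltrimethylsilane | C#C[Si](C)(C)C | starting material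
12 | trimethyl(but-3-en-1-yn-1-yl)silane | C=CC#C[Si](C)(C)C | intermediate
13 | 1-bromobut-3-en-1-yne | C=CC#CBr | intermediate
14 | (1Z)-1-bromo-2-iodobuta-1,3-diene | Br/C=C(\I)C=C | intermediate
15 | iodo{2-[(1R,4R,6S)-4-bromo-2,2,6-trimethyl-7-oxabicyclo[4.1.0]heptan-1-yl]ethyl}zinc | C[C@]12C[C@H](Br)CC(C)(C)[C@@]1(CC[Zn]I)O2 | intermediate
16 | (1R,4R,6S)-4-bromo-1-[(3E)-3-(bromomethylidene)pent-4-en-1-yl]-2,2,6-trimethyl-7-oxabicyclo[4.1.0]heptane | C[C@]12C[C@H](Br)CC(C)(C)[C@@]1(CC/C(C=C)=C\Br)O2 | intermediate
17 | (1S,3R,6S)-3-bromo-9-[(E)-bromomethylidene]-1,5,5-trimethylspiro[5.5]undec-7-en-1-ol | CC1(C)C[C@@H](Br)C[C@](C)(O)[C@@]12C=C/C(=C/Br)CC2 | target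

**Step count.** Total: 9 steps. Longest linear sequence: 6 steps (steps 1–5 and 9); the diene branch is steps 6–8.

**Steps most likely to fail**

1. Step 9. The tetrasubstituted epoxide may be opened or rearranged (halide attack, 1,2-shift) by the zinc halides while the organozinc is formed and coupled, so that little intact epoxy triene reaches the Lewis acid. The fallback makes the C4–C3 bond before the epoxide exists. It sets out from 7: iodine–lithium exchange (t-BuLi, 3 equiv) in the presence of B-methoxy-9-BBN, then Suzuki–Miyaura coupling with 14 (PdCl2(dppf), K3PO4, DMF) should give (1R)-4-[(3E)-3-(bromomethylidene)pent-4-en-1-yl]-3,5,5-trimethylcyclohex-3-en-1-ol F1. Hydroxyl-directed epoxidation (VO(acac)2, t-BuOOH), which should leave the remote bromodiene alone, gives the epoxy alcohol (1S,3S,6R)-6-[(3E)-3-(bromomethylidene)pent-4-en-1-yl]-1,5,5-trimethyl-7-oxabicyclo[4.1.0]heptan-3-ol F2. Appel bromination with inversion returns to the route at 16, which is isolated and cyclised with MeAlCl2 as in the last stage of step 9.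

2. Step 8. Iodide may add in a conjugate sense along the enyne, and the volatile bromoenyne may oligomerize in acid, in place of clean anti addition across the triple bond. The fallback carries out the hydroiodination before the vinyl group exists. It sets out from 11: lithiation and addition to paraformaldehyde gives 3-(trimethylsilyl)prop-2-yn-1-ol F3, and NBS with AgNO3 gives 3-bromoprop-2-yn-1-ol F4. LiI in AcOH gives (2Z)-3-bromo-2-iodoprop-2-en-1-ol F5, MnO2 gives (2Z)-3-bromo-2-iodoprop-2-enal F6, and Wittig methylenation (Ph3P=CH2) returns to the route at 14.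

3. Step 5. E2 elimination of the axial oxyphosphonium group and opening of the epoxide by bromide may compete with substitution at the secondary carbon. The fallback replaces the one-flask oxyphosphonium activation by an isolated sulfonate and a separate displacement. It sets out from 8: Tf2O and 2,6-lutidine at −78 °C give (1S,3S,6R)-6-(2-iodoethyl)-1,5,5-trimethyl-7-oxabicyclo[4.1.0]heptan-3-yl trifluoromethanesulfonate F7, and displacement with tetrabutylammonium bromide at −40 → 0 °C (SN2, inversion) returns to the route at 9.

**Further compounds**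
F1 | step 9 | (1R)-4-[(3E)-3-(bromomethylidene)pent-4-en-1-yl]-3,5,5-trimethylcyclohex-3-en-1-ol | CC1=C(CC/C(C=C)=C\Br)C(C)(C)C[C@H](O)C1
F2 | step 9 | (1S,3S,6R)-6-[(3E)-3-(bromomethylidene)pent-4-en-1-yl]-1,5,5-trimethyl-7-oxabicyclo[4.1.0]heptan-3-ol | C[C@]12C[C@@H](O)CC(C)(C)[C@@]1(CC/C(C=C)=C\Br)O2
F3 | step 8 | 3-(trimethylsilyl)prop-2-yn-1-ol | OCC#C[Si](C)(C)C
F4 | step 8 | 3-bromoprop-2-yn-1-ol | OCC#CBr
F5 | step 8 | (2Z)-3-bromo-2-iodoprop-2-en-1-ol | Br/C=C(\I)CO
F6 | step 8 | (2Z)-3-bromo-2-iodoprop-2-enal | Br/C=C(\I)C=O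
F7 | step 5 | (1S,3S,6R)-6-(2-iodoethyl)-1,5,5-trimethyl-7-oxabicyclo[4.1.0]heptan-3-yl trifluoromethanesulfonate | C[C@]12C[C@@H](OS(=O)(=O)C(F)(F)F)CC(C)(C)[C@@]1(CCI)O2
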